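**Retrosynthetic overview**
1. Target 42 ⇐ Yamaguchi angeloylation of the C5 alcohol, then desilylation; the C2 ketone comes from ozonolysis of a 1,1-disubstituted alkene; the C11 methyl comes from lactone-enolate methylation and kinetic protonation.
2. cis-γ-Lactone (second ring) ⇐ α-bromination of a C5 ketone and intramolecular carboxylate displacement; the C5 carbinol ⇐ hydroxyl-directed reduction.
3. C1 tertiary carbinol ⇐ alkenylcerium 22 (side chain C2–C4/C15, carbinol from ketoreductase reduction of ethyl acetoacetate) + α-silyloxy ketone 13.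
4. 13 ⇐ Cu-catalysed asymmetric Me2Zn addition with silyl enol ether trapping, then hydroboration–oxidation, on cycloheptenone 8.
5. 8 (seven-membered ring, formed first, by RCM) ⇐ Cu/Josiphos asymmetric conjugate addition of butenylmagnesium bromide to enoate 3 (first stereocentre).

Assumption: for the chiral ligands and the ketoreductase, the enantiomer (or enzyme variant) that gives the stated configuration is used; the sense of induction was not checked against the literature.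
Abbreviations: TBSO = tert-butyldimethylsilyloxy, TBDPSO = tert-butyldiphenylsilyloxy, TESO = triethylsilyloxy, TMS = trimethylsilyl. Atom labels C1–C15 in the Why lines follow the natural-product skeleton (C1 tertiary carbinol, C5 ester carbon, C6 lactone O-carbon, C7 ring-fusion carbon, C10 methyl-bearing carbon, C11 lactone α-carbon).

**Step 1**
Reactants: 1 tert-butyl(but-3-en-1-yloxy)dimethylsilane; 2 methyl acrylate
Product: 3 methyl (2E)-5-(TBSO)pent-2-enoate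
Conditions: 2 (3 equiv), Hoveyda–Grubbs II (2 mol%), CH2Cl2, 40 °C
Reagents that add atoms: none
Why: Olefin cross-metathesis of a terminal alkene with excess acrylate gives the E-enoate selectively and leaves the silyl ether untouched.

**Step 2**
Reactants: 3 methyl (2E)-5-(TBSO)pent-2-enoate; 4 but-3-en-1-ylmagnesium bromide
Product: 5 methyl (3S)-3-[2-(TBSO)ethyl]hept-6-enoate
Conditions: 4 (1.2 equiv), CuBr·SMe2 (5 mol%), Josiphos ligand (6 mol%), t-BuOMe, −75 °C; NH4Cl aq.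
Reagents that add atoms: none
Why: Copper/Josiphos-catalysed asymmetric conjugate addition of a Grignard reagent to an E-enoate sets the first stereocentre (C7) by catalyst control.

**Step 3**
Reactants: 5 methyl (3S)-3-[2-(TBSO)ethyl]hept-6-enoate
Product: 6 (3S)-3-[2-(TBSO)ethyl]-N-methoxy-N-methylhept-6-enamide
Conditions: MeNH(OMe)·HCl, i-PrMgCl, THF, −20 °C
Reagents that add atoms: N,O-dimethylhydroxylamine hydrochloride, CNOC.Cl
Why: Direct Weinreb amidation of the methyl ester through the magnesium amide does not touch the stereocentre, the silyl ether or the alkene.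

**Step 4**
Reactants: 6 (3S)-3-[2-(TBSO)ethyl]-N-methoxy-N-methylhept-6-enamide
Product: 7 (5S)-5-[2-(TBSO)ethyl]nona-1,8-dien-3-one
Conditions: CH2=CHMgBr, THF, −78 → 0 °C; inverse quench into cold 1 M HCl
Reagents that add atoms: vinylmagnesium bromide, C=C[Mg]Br
Why: In this Weinreb ketone synthesis the chelated tetrahedral intermediate prevents over-addition, and the cold acidic quench prevents conjugate addition of the released amine to the vinyl ketone.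

**Step 5**
Reactants: 7 (5S)-5-[2-(TBSO)ethyl]nona-1,8-dien-3-one
Product: 8 (6S)-6-[2-(TBSO)ethyl]cyclohept-2-en-1-one
Conditions: Grubbs II (3 mol%), CH2Cl2 (5 mM), 40 °C
Reagents that add atoms: none
Why: Ring-closing metathesis of the 1,8-diene at high dilution forms the seven-membered enone with loss of ethene.

**Step 6**
Reactants: 8 (6S)-6-[2-(TBSO)ethyl]cyclohept-2-en-1-one
Product: 10 tert-butyl{[(3S,6S)-6-[2-(TBSO)ethyl]-3-methylcyclohept-1-en-1-yl]oxy}dimethylsilane, via methylzinc enolate 9 (not isolated)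
Conditions: Me2Zn (1.5 equiv), Cu(OTf)2 (2 mol%), Feringa phosphoramidite (4 mol%), toluene, −25 °C; then TBSOTf, −25 → 0 °C
Reagents that add atoms: dimethylzinc, C[Zn]C; tert-butyldimethylsilyl trifluoromethanesulfonate, CC(C)(C)[Si](C)(C)OS(=O)(=O)C(F)(F)F
Why: Copper/phosphoramidite-catalysed asymmetric conjugate addition sets C10 by catalyst control cis to the remote side chain, and the zinc enolate is trapped regiospecifically as the silyl enol ether.

**Step 7**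
Reactants: 10 tert-butyl{[(3S,6S)-6-[2-(TBSO)ethyl]-3-methylcyclohept-1-en-1-yl]oxy}dimethylsilane
Product: 12 (1R,2R,4S,7S)-2-(TBSO)-4-[2-(TBSO)ethyl]-7-methylcycloheptan-1-ol, via alkylborane 11 (not isolated)
Conditions: BH3·THF, THF, 0 °C → rt; then NaBO3·4H2O, H2O, rt
Reagents that add atoms: sodium perborate, [Na+].[Na+].O[B-]1(O)OO[B-](O)(O)OO1
Why: Hydroboration–oxidation of the silyl enol ether puts boron on the non-oxygenated carbon anti to the adjacent methyl group, so syn addition gives the trans silyloxy alcohol with the C5 oxygen cis to the methyl group.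

**Step 8**
Reactants: 12 (1R,2R,4S,7S)-2-(TBSO)-4-[2-(TBSO)ethyl]-7-methylcycloheptan-1-ol
Product: 13 (2R,4S,7S)-2-(TBSO)-4-[2-(TBSO)ethyl]-7-methylcycloheptan-1-one
Conditions: Dess–Martin periodinane, NaHCO3, CH2Cl2, 0 °C → rt
Reagents that add atoms: none
Why: Buffered Dess–Martin oxidation converts the secondary alcohol into the ketone without epimerising the two α-centres.

**Step 9**
Reactants: 14 ethyl acetoacetate
Product: 15 ethyl (3R)-3-hydroxybutanoate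
Conditions: (R)-selective ketoreductase, NADP+ (cat.), i-PrOH, phosphate buffer pH 7, 30 °C
Reagents that add atoms: none
Why: Ketoreductase-catalysed asymmetric reduction of the β-keto ester, with cofactor recycling by isopropanol, sets the side-chain carbinol (C4) in high ee.

**Step 10**
Reactants: 15 ethyl (3R)-3-hydroxybutanoate
Product: 16 ethyl (3R)-3-(TBDPSO)butanoate
Conditions: TBDPSCl, imidazole, DMF, rt
Reagents that add atoms: tert-butyl(chloro)diphenylsilane, CC(C)(C)[Si](Cl)(c1ccccc1)c1ccccc1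
Why: Silylation of the secondary alcohol gives an ether that survives the organometallic, oxidative and early fluoride steps.

**Step 11**
Reactants: 16 ethyl (3R)-3-(TBDPSO)butanoate
Product: 17 (3R)-3-(TBDPSO)butanal
Conditions: DIBAL-H, CH2Cl2, −78 °C; Rochelle salt
Reagents that add atoms: none
Why: DIBAL-H partial reduction at −78 °C stops at the aldehyde through the stable aluminium hemiacetal.

**Step 12**
Reactants: 17 (3R)-3-(TBDPSO)butanal
Product: 18 tert-butyl[(2R)-pent-4-yn-2-yloxy]diphenylsilane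
Conditions: dimethyl (1-diazo-2-oxopropyl)phosphonate, K2CO3, MeOH, 0 °C → rt
Reagents that add atoms: dimethyl (1-diazo-2-oxopropyl)phosphonate, COP(=O)(OC)C(=[N+]=[N-])C(C)=O
Why: Seyferth–Gilbert homologation with the Ohira–Bestmann reagent turns the aldehyde into the terminal alkyne under conditions mild enough for the β-silyloxy group.

**Step 13**
Reactants: 18 tert-butyl[(2R)-pent-4-yn-2-yloxy]diphenylsilane
Product: 20 {[(2R)-4-bromopent-4-en-2-yl]oxy}(tert-butyl)diphenylsilane, via bromoalkenylborane 19 (not isolated)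
Conditions: B-Br-9-BBN, CH2Cl2, 0 °C; then AcOH, 0 °C → rt
Reagents that add atoms: B-bromo-9-borabicyclo[3.3.1]nonane, BrB1C2CCCC1CCC2
Why: Bromoboration of the terminal alkyne puts bromine on the internal carbon, and protonolysis of the C–B bond gives the 2-bromo-1-alkene.

**Step 14**
Reactants: 20 {[(2R)-4-bromopent-4-en-2-yl]oxy}(tert-butyl)diphenylsilane; 13 (2R,4S,7S)-2-(TBSO)-4-[2-(TBSO)ethyl]-7-methylcycloheptan-1-one
Product: 23 (1R,2R,4S,7S)-2-(TBSO)-4-[2-(TBSO)ethyl]-7-methyl-1-[(4R)-4-(TBDPSO)pent-1-en-2-yl]cycloheptan-1-ol, via alkenyllithium 21 (not isolated), via alkenylcerium dichloride 22 (not isolated)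
Conditions: 20 (2.5 equiv), t-BuLi (2 equiv per 20), Et2O, −78 °C; CeCl3, THF, −78 °C; then 13, −78 °C; NH4Cl aq.
Reagents that add atoms: none
Why: Bromine–lithium exchange and transmetalation give a weakly basic alkenylcerium reagent whose 1,2-addition occurs anti to both α-substituents of the ketone (methyl and silyloxy on the same face) and so sets the C1 tertiary carbinol.

**Step 15**
Reactants: 23 (1R,2R,4S,7S)-2-(TBSO)-4-[2-(TBSO)ethyl]-7-methyl-1-[(4R)-4-(TBDPSO)pent-1-en-2-yl]cycloheptan-1-ol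
Product: 24 (1R,2R,4S,7S)-4-(2-hydroxyethyl)-7-methyl-1-[(4R)-4-(TBDPSO)pent-1-en-2-yl]cycloheptane-1,2-diol
Conditions: HF·pyridine, pyridine, THF, 0 °C → rt
Reagents that add atoms: none
Why: Buffered HF·pyridine desilylation removes the primary and the secondary TBS ether while the more robust TBDPS ether stays.

**Step 16**
Reactants: 24 (1R,2R,4S,7S)-4-(2-hydroxyethyl)-7-methyl-1-[(4R)-4-(TBDPSO)pent-1-en-2-yl]cycloheptane-1,2-diol
Product: 25 2-[(1S,4R,5S)-4-hydroxy-5-methyl-3-oxo-4-[(4R)-4-(TBDPSO)pent-1-en-2-yl]cycloheptyl]acetaldehyde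
Conditions: IBX (3 equiv), DMSO, rt
Reagents that add atoms: none
Why: IBX oxidation takes the primary alcohol to the aldehyde and the secondary alcohol to the ketone without cleaving the vicinal diol, and the tertiary alcohol is inert.

**Step 17**
Reactants: 25 2-[(1S,4R,5S)-4-hydroxy-5-methyl-3-oxo-4-[(4R)-4-(TBDPSO)pent-1-en-2-yl]cycloheptyl]acetaldehyde
Product: 26 2-[(1R,4R,5S)-4-hydroxy-5-methyl-3-oxo-4-[(4R)-4-(TBDPSO)pent-1-en-2-yl]cycloheptyl]acetic acid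
Conditions: NaClO2, NaH2PO4, 2-methyl-2-butene, t-BuOH/H2O, 0 °C → rt
Reagents that add atoms: sodium chlorite, [Na+].[O-]Cl=O
Why: Pinnick oxidation converts only the aldehyde into the acid, and the scavenger protects the side-chain alkene from HOCl.

**Step 18**
Reactants: 26 2-[(1R,4R,5S)-4-hydroxy-5-methyl-3-oxo-4-[(4R)-4-(TBDPSO)pent-1-en-2-yl]cycloheptyl]acetic acid
Product: 29 (3aS,6S,7R,8aR)-7-hydroxy-6-methyl-7-[(4R)-4-(TBDPSO)pent-1-en-2-yl]hexahydro-2H-cyclohepta[b]furan-2,8(3H)-dione, via tris-TMS enol ether 27 (not isolated), via α-bromo ketone 28 (not isolated)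
Conditions: TMSOTf, Et3N, CH2Cl2, 0 °C; NBS, THF, −78 °C; then NaHCO3 aq., rt; citric acid, MeOH
Reagents that add atoms: none
Why: Soft enolisation can only go toward C6 (C1 is quaternary), bromination of the silyl enol ether occurs anti to the C7 side chain, and intramolecular SN2 displacement by the carboxylate closes the cis-fused γ-lactone with inversion.

**Step 19**
Reactants: 29 (3aS,6S,7R,8aR)-7-hydroxy-6-methyl-7-[(4R)-4-(TBDPSO)pent-1-en-2-yl]hexahydro-2H-cyclohepta[b]furan-2,8(3H)-dione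
Product: 30 (3aS,6S,7R,8S,8aR)-7,8-dihydroxy-6-methyl-7-[(4R)-4-(TBDPSO)pent-1-en-2-yl]octahydro-2H-cyclohepta[b]furan-2-one
Conditions: Me4NBH(OAc)3, AcOH/MeCN, −30 °C
Reagents that add atoms: none
Why: Hydroxyl-directed (Saksena–Evans) reduction delivers hydride intramolecularly from the face of the C1 hydroxyl and so gives the trans diol with the correct C5 carbinol.

**Step 20**
Reactants: 30 (3aS,6S,7R,8S,8aR)-7,8-dihydroxy-6-methyl-7-[(4R)-4-(TBDPSO)pent-1-en-2-yl]octahydro-2H-cyclohepta[b]furan-2-one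
Product: 31 (3aS,6S,7R,8S,8aR)-6-methyl-7-[(4R)-4-(TBDPSO)pent-1-en-2-yl]-7,8-bis(TESO)octahydro-2H-cyclohepta[b]furan-2-one
Conditions: TESOTf, 2,6-lutidine, CH2Cl2, −78 → 0 °C
Reagents that add atoms: triethylsilyl trifluoromethanesulfonate, CC[Si](CC)(CC)OS(=O)(=O)C(F)(F)F
Why: Silyl triflate silylation protects both hydroxyls, including the tertiary one, so that the lactone α-position is the only acidic site.

**Step 21**
Reactants: 31 (3aS,6S,7R,8S,8aR)-6-methyl-7-[(4R)-4-(TBDPSO)pent-1-en-2-yl]-7,8-bis(TESO)octahydro-2H-cyclohepta[b]furan-2-one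
Product: 33 (3S,3aS,6S,7R,8S,8aR)-3,6-dimethyl-7-[(4R)-4-(TBDPSO)pent-1-en-2-yl]-7,8-bis(TESO)octahydro-2H-cyclohepta[b]furan-2-one, via lithium enolate 32 (not isolated)
Conditions: LDA (1.2 equiv), THF, −78 °C; MeI, −78 → −40 °C
Reagents that add atoms: iodomethane, CI
Why: Lactone enolate alkylation introduces the C11 methyl group from the convex face, and this provisional configuration is reset in the next step.

**Step 22**
Reactants: 33 (3S,3aS,6S,7R,8S,8aR)-3,6-dimethyl-7-[(4R)-4-(TBDPSO)pent-1-en-2-yl]-7,8-bis(TESO)octahydro-2H-cyclohepta[b]furan-2-one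
Product: 35 (3R,3aS,6S,7R,8S,8aR)-3,6-dimethyl-7-[(4R)-4-(TBDPSO)pent-1-en-2-yl]-7,8-bis(TESO)octahydro-2H-cyclohepta[b]furan-2-one, via lithium enolate 34 (not isolated)
Conditions: LDA (1.5 equiv), THF, −78 → −40 °C; then 2,6-di-tert-butyl-4-methylphenol, −78 °C; NH4Cl aq.
Reagents that add atoms: none
Why: Kinetic protonation of the lactone enolate by a bulky phenol from the convex face of the cis-fused bicycle puts the C11 methyl on the concave face, as in the target.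

**Step 23**
Reactants: 35 (3R,3aS,6S,7R,8S,8aR)-3,6-dimethyl-7-[(4R)-4-(TBDPSO)pent-1-en-2-yl]-7,8-bis(TESO)octahydro-2H-cyclohepta[b]furan-2-one
Product: 37 (3R,3aS,6S,7S,8S,8aR)-3,6-dimethyl-7-[(3R)-3-(TBDPSO)butanoyl]-7,8-bis(TESO)octahydro-2H-cyclohepta[b]furan-2-one, via ozonide 36 (not isolated)
Conditions: O3, CH2Cl2, −78 °C; then Me2S, −78 °C → rt
Reagents that add atoms: ozone, [O-][O+]=O
Why: Ozonolysis of the only C=C bond with reductive work-up unmasks the C2 ketone.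

**Step 24**
Reactants: 37 (3R,3aS,6S,7S,8S,8aR)-3,6-dimethyl-7-[(3R)-3-(TBDPSO)butanoyl]-7,8-bis(TESO)octahydro-2H-cyclohepta[b]furan-2-one
Product: 38 (3R,3aS,6S,7S,8S,8aR)-7,8-dihydroxy-3,6-dimethyl-7-[(3R)-3-(TBDPSO)butanoyl]octahydro-2H-cyclohepta[b]furan-2-one
Conditions: HF·pyridine, pyridine, THF, 0 °C
Reagents that add atoms: none
Why: Selective desilylation works because TES ethers are far more labile to HF·pyridine than the TBDPS ether.

**Step 25**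
Reactants: 38 (3R,3aS,6S,7S,8S,8aR)-7,8-dihydroxy-3,6-dimethyl-7-[(3R)-3-(TBDPSO)butanoyl]octahydro-2H-cyclohepta[b]furan-2-one; 39 angelic acid
Product: 41 (3R,3aS,6S,7S,8S,8aR)-7-hydroxy-3,6-dimethyl-2-oxo-7-[(3R)-3-(TBDPSO)butanoyl]octahydro-2H-cyclohepta[b]furan-8-yl (2Z)-2-methylbut-2-enoate, via mixed anhydride 40 (not isolated)
Conditions: 39, 2,4,6-trichlorobenzoyl chloride, Et3N, toluene, rt; then 38, toluene, 80 °C
Reagents that add atoms: none
Why: Yamaguchi esterification without DMAP acylates only the secondary C5 hydroxyl (the tertiary one is inert) and avoids Z to E isomerisation of the angelate.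

**Step 26**
Reactants: 41 (3R,3aS,6S,7S,8S,8aR)-7-hydroxy-3,6-dimethyl-2-oxo-7-[(3R)-3-(TBDPSO)butanoyl]octahydro-2H-cyclohepta[b]furan-8-yl (2Z)-2-methylbut-2-enoate
Product: 42 (3R,3aS,6S,7S,8S,8aR)-7-hydroxy-7-[(3R)-3-hydroxybutanoyl]-3,6-dimethyl-2-oxooctahydro-2H-cyclohepta[b]furan-8-yl (2Z)-2-methylbut-2-enoate
Conditions: HF·pyridine, THF, 0 °C → rt
Reagents that add atoms: none
Why: Mildly acidic fluoride desilylation frees the C4 carbinol without β-elimination of the β-hydroxy ketone or isomerisation of the angelate, and gives the target.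

**Compound list**
1 | tert-butyl(but-3-en-1-yloxy)dimethylsilane | C=CCCO[Si](C)(C)C(C)(C)C | starting material
2 | methyl acrylate | C=CC(=O)OC | starting material
3 | methyl (2E)-5-(TBSO)pent-2-enoate | COC(=O)/C=C/CCO[Si](C)(C)C(C)(C)C | intermediate
4 | but-3-en-1-ylmagnesium bromide | C=CCC[Mg]Br | starting material
5 | methyl (3S)-3-[2-(TBSO)ethyl]hept-6-enoate | COC(=O)C[C@H](CCO[Si](C)(C)C(C)(C)C)CCC=C | intermediate
6 | (3S)-3-[2-(TBSO)ethyl]-N-methoxy-N-methylhept-6-enamide | CON(C)C(=O)C[C@H](CCO[Si](C)(C)C(C)(C)C)CCC=C | intermediate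
7 | (5S)-5-[2-(TBSO)ethyl]nona-1,8-dien-3-one | C=CC(=O)C[C@H](CCO[Si](C)(C)C(C)(C)C)CCC=C | intermediate
8 | (6S)-6-[2-(TBSO)ethyl]cyclohept-2-en-1-one | O=C1C[C@H](CCO[Si](C)(C)C(C)(C)C)CCC=C1 | intermediate
9 | methylzinc (3S,6S)-6-[2-(TBSO)ethyl]-3-methylcyclohept-1-en-1-olate | C[Zn]OC=1C[C@H](CCO[Si](C)(C)C(C)(C)C)CC[C@H](C)C=1 | intermediate (not isolated)
10 | tert-butyl{[(3S,6S)-6-[2-(TBSO)ethyl]-3-methylcyclohept-1-en-1-yl]oxy}dimethylsilane | CC(C)(C)[Si](C)(C)OC=1C[C@H](CCO[Si](C)(C)C(C)(C)C)CC[C@H](C)C=1 | intermediate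
11 | [(1R,2R,4S,7S)-2-(TBSO)-4-[2-(TBSO)ethyl]-7-methylcycloheptyl]borane | CC(C)(C)[Si](C)(C)O[C@@H]1C[C@H](CCO[Si](C)(C)C(C)(C)C)CC[C@H](C)[C@H]1B | intermediate (not isolated)
12 | (1R,2R,4S,7S)-2-(TBSO)-4-[2-(TBSO)ethyl]-7-methylcycloheptan-1-ol | CC(C)(C)[Si](C)(C)O[C@@H]1C[C@H](CCO[Si](C)(C)C(C)(C)C)CC[C@H](C)[C@H]1O | intermediate
13 | (2R,4S,7S)-2-(TBSO)-4-[2-(TBSO)ethyl]-7-methylcycloheptan-1-one | CC(C)(C)[Si](C)(C)O[C@@H]1C[C@H](CCO[Si](C)(C)C(C)(C)C)CC[C@H](C)C1=O | intermediate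
14 | ethyl acetoacetate | CCOC(=O)CC(C)=O | starting material
15 | ethyl (3R)-3-hydroxybutanoate | CCOC(=O)C[C@@H](C)O | intermediate
16 | ethyl (3R)-3-(TBDPSO)butanoate | CCOC(=O)C[C@@H](C)O[Si](c1ccccc1)(c1ccccc1)C(C)(C)C | intermediate
17 | (3R)-3-(TBDPSO)butanal | O=CC[C@@H](C)O[Si](c1ccccc1)(c1ccccc1)C(C)(C)C | intermediate
18 | tert-butyl[(2R)-pent-4-yn-2-yloxy]diphenylsilane | C#CC[C@@H](C)O[Si](c1ccccc1)(c1ccccc1)C(C)(C)C | intermediate
19 | 9-[(1Z,4R)-2-bromo-4-(TBDPSO)pent-1-en-1-yl]-9-borabicyclo[3.3.1]nonane | Br/C(C[C@@H](C)O[Si](c1ccccc1)(c1ccccc1)C(C)(C)C)=C\B1C2CCCC1CCC2 | intermediate (not isolated)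
20 | {[(2R)-4-bromopent-4-en-2-yl]oxy}(tert-butyl)diphenylsilane | C=C(Br)C[C@@H](C)O[Si](c1ccccc1)(c1ccccc1)C(C)(C)C | intermediate
21 | [(4R)-4-(TBDPSO)pent-1-en-2-yl]lithium | [Li]C(=C)C[C@@H](C)O[Si](c1ccccc1)(c1ccccc1)C(C)(C)C | intermediate (not isolated)
22 | dichloro[(4R)-4-(TBDPSO)pent-1-en-2-yl]cerium | Cl[Ce](Cl)C(=C)C[C@@H](C)O[Si](c1ccccc1)(c1ccccc1)C(C)(C)C | intermediate (not isolated)
23 | (1R,2R,4S,7S)-2-(TBSO)-4-[2-(TBSO)ethyl]-7-methyl-1-[(4R)-4-(TBDPSO)pent-1-en-2-yl]cycloheptan-1-ol | CC(C)(C)[Si](C)(C)O[C@@H]1C[C@H](CCO[Si](C)(C)C(C)(C)C)CC[C@H](C)[C@@]1(O)C(=C)C[C@@H](C)O[Si](c1ccccc1)(c1ccccc1)C(C)(C)C | intermediate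
24 | (1R,2R,4S,7S)-4-(2-hydroxyethyl)-7-methyl-1-[(4R)-4-(TBDPSO)pent-1-en-2-yl]cycloheptane-1,2-diol | O[C@@H]1C[C@H](CCO)CC[C@H](C)[C@@]1(O)C(=C)C[C@@H](C)O[Si](c1ccccc1)(c1ccccc1)C(C)(C)C | intermediate
25 | 2-[(1S,4R,5S)-4-hydroxy-5-methyl-3-oxo-4-[(4R)-4-(TBDPSO)pent-1-en-2-yl]cycloheptyl]acetaldehyde | O=C1C[C@H](CC=O)CC[C@H](C)[C@@]1(O)C(=C)C[C@@H](C)O[Si](c1ccccc1)(c1ccccc1)C(C)(C)C | intermediate
26 | 2-[(1R,4R,5S)-4-hydroxy-5-methyl-3-oxo-4-[(4R)-4-(TBDPSO)pent-1-en-2-yl]cycloheptyl]acetic acid | O=C1C[C@H](CC(=O)O)CC[C@H](C)[C@@]1(O)C(=C)C[C@@H](C)O[Si](c1ccccc1)(c1ccccc1)C(C)(C)C | intermediate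
27 | trimethylsilyl 2-[(1S,4R,5S)-5-methyl-4-[(4R)-4-(TBDPSO)pent-1-en-2-yl]-3,4-bis(trimethylsilyloxy)cyclohept-2-en-1-yl]acetate | C[Si](C)(C)OC1=C[C@H](CC(=O)O[Si](C)(C)C)CC[C@H](C)[C@@]1(O[Si](C)(C)C)C(=C)C[C@@H](C)O[Si](c1ccccc1)(c1ccccc1)C(C)(C)C | intermediate (not isolated)
28 | trimethylsilyl 2-[(1S,2S,4R,5S)-2-bromo-5-methyl-3-oxo-4-[(4R)-4-(TBDPSO)pent-1-en-2-yl]-4-(trimethylsilyloxy)cycloheptyl]acetate | O=C1[C@@H](Br)[C@H](CC(=O)O[Si](C)(C)C)CC[C@H](C)[C@@]1(O[Si](C)(C)C)C(=C)C[C@@H](C)O[Si](c1ccccc1)(c1ccccc1)C(C)(C)C | intermediate (not isolated)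
29 | (3aS,6S,7R,8aR)-7-hydroxy-6-methyl-7-[(4R)-4-(TBDPSO)pent-1-en-2-yl]hexahydro-2H-cyclohepta[b]furan-2,8(3H)-dione | O=C1[C@@H]2OC(=O)C[C@@H]2CC[C@H](C)[C@@]1(O)C(=C)C[C@@H](C)O[Si](c1ccccc1)(c1ccccc1)C(C)(C)C | intermediate
30 | (3aS,6S,7R,8S,8aR)-7,8-dihydroxy-6-methyl-7-[(4R)-4-(TBDPSO)pent-1-en-2-yl]octahydro-2H-cyclohepta[b]furan-2-one | O[C@H]1[C@@H]2OC(=O)C[C@@H]2CC[C@H](C)[C@@]1(O)C(=C)C[C@@H](C)O[Si](c1ccccc1)(c1ccccc1)C(C)(C)C | intermediate
31 | (3aS,6S,7R,8S,8aR)-6-methyl-7-[(4R)-4-(TBDPSO)pent-1-en-2-yl]-7,8-bis(TESO)octahydro-2H-cyclohepta[b]furan-2-one | CC[Si](CC)(CC)O[C@H]1[C@@H]2OC(=O)C[C@@H]2CC[C@H](C)[C@@]1(O[Si](CC)(CC)CC)C(=C)C[C@@H](C)O[Si](c1ccccc1)(c1ccccc1)C(C)(C)C | intermediate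
32 | lithium enolate of 31 | CC[Si](CC)(CC)O[C@H]1[C@@H]2OC(O[Li])=C[C@@H]2CC[C@H](C)[C@@]1(O[Si](CC)(CC)CC)C(=C)C[C@@H](C)O[Si](c1ccccc1)(c1ccccc1)C(C)(C)C | intermediate (not isolated)
33 | (3S,3aS,6S,7R,8S,8aR)-3,6-dimethyl-7-[(4R)-4-(TBDPSO)pent-1-en-2-yl]-7,8-bis(TESO)octahydro-2H-cyclohepta[b]furan-2-one | CC[Si](CC)(CC)O[C@H]1[C@@H]2OC(=O)[C@@H](C)[C@@H]2CC[C@H](C)[C@@]1(O[Si](CC)(CC)CC)C(=C)C[C@@H](C)O[Si](c1ccccc1)(c1ccccc1)C(C)(C)C | intermediate
34 | lithium enolate of 33 | CC[Si](CC)(CC)O[C@H]1[C@@H]2OC(O[Li])=C(C)[C@@H]2CC[C@H](C)[C@@]1(O[Si](CC)(CC)CC)C(=C)C[C@@H](C)O[Si](c1ccccc1)(c1ccccc1)C(C)(C)C | intermediate (not isolated)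
35 | (3R,3aS,6S,7R,8S,8aR)-3,6-dimethyl-7-[(4R)-4-(TBDPSO)pent-1-en-2-yl]-7,8-bis(TESO)octahydro-2H-cyclohepta[b]furan-2-one | CC[Si](CC)(CC)O[C@H]1[C@@H]2OC(=O)[C@H](C)[C@@H]2CC[C@H](C)[C@@]1(O[Si](CC)(CC)CC)C(=C)C[C@@H](C)O[Si](c1ccccc1)(c1ccccc1)C(C)(C)C | intermediate
36 | ozonide (1,2,4-trioxolane at the side-chain alkene) of 35 | CC[Si](CC)(CC)O[C@H]1[C@@H]2OC(=O)[C@H](C)[C@@H]2CC[C@H](C)[C@@]1(O[Si](CC)(CC)CC)C3(C[C@@H](C)O[Si](c4ccccc4)(c4ccccc4)C(C)(C)C)OCOO3 | intermediate (not isolated)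
37 | (3R,3aS,6S,7S,8S,8aR)-3,6-dimethyl-7-[(3R)-3-(TBDPSO)butanoyl]-7,8-bis(TESO)octahydro-2H-cyclohepta[b]furan-2-one | CC[Si](CC)(CC)O[C@H]1[C@@H]2OC(=O)[C@H](C)[C@@H]2CC[C@H](C)[C@@]1(O[Si](CC)(CC)CC)C(=O)C[C@@H](C)O[Si](c1ccccc1)(c1ccccc1)C(C)(C)C | intermediate
38 | (3R,3aS,6S,7S,8S,8aR)-7,8-dihydroxy-3,6-dimethyl-7-[(3R)-3-(TBDPSO)butanoyl]octahydro-2H-cyclohepta[b]furan-2-one | O[C@H]1[C@@H]2OC(=O)[C@H](C)[C@@H]2CC[C@H](C)[C@@]1(O)C(=O)C[C@@H](C)O[Si](c1ccccc1)(c1ccccc1)C(C)(C)C | intermediate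
39 | angelic acid [(2Z)-2-methylbut-2-enoic acid] | C/C=C(/C)C(=O)O | starting material
40 | (2Z)-2-methylbut-2-enoic 2,4,6-trichlorobenzoic anhydride | C/C=C(/C)C(=O)OC(=O)c1c(Cl)cc(Cl)cc1Cl | intermediate (not isolated)
41 | (3R,3aS,6S,7S,8S,8aR)-7-hydroxy-3,6-dimethyl-2-oxo-7-[(3R)-3-(TBDPSO)butanoyl]octahydro-2H-cyclohepta[b]furan-8-yl (2Z)-2-methylbut-2-enoate | C/C=C(/C)C(=O)O[C@H]1[C@@H]2OC(=O)[C@H](C)[C@@H]2CC[C@H](C)[C@@]1(O)C(=O)C[C@@H](C)O[Si](c1ccccc1)(c1ccccc1)C(C)(C)C | intermediate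
42 | (3R,3aS,6S,7S,8S,8aR)-7-hydroxy-7-[(3R)-3-hydroxybutanoyl]-3,6-dimethyl-2-oxooctahydro-2H-cyclohepta[b]furan-8-yl (2Z)-2-methylbut-2-enoate | C/C=C(/C)C(=O)O[C@H]1[C@@H]2OC(=O)[C@H](C)[C@@H]2CC[C@H](C)[C@@]1(O)C(=O)C[C@@H](C)O | target

**Count**
Total steps: 26. Longest linear sequence: 21 steps (steps 1–8, then 14–26); the side-chain branch is steps 9–13.

**Three steps most likely to fail, with fallbacks**

Step 18 (bromination and lactonisation; three stages in one flask beside an acid-sensitive tertiary allylic alcohol). The fallback sets out from 26 and comes back at 29. The silyl enol ether is formed as before but is oxidised with dimethyldioxirane (Rubottom oxidation, anti to the side chain) and desilylated with mild acid, which gives 2-[(1S,2S,4R,5S)-2,4-dihydroxy-5-methyl-3-oxo-4-[(4R)-4-(TBDPSO)pent-1-en-2-yl]cycloheptyl]acetic acid F1. Intramolecular Mitsunobu lactonisation (PPh3, DIAD, THF) then closes the C–O bond with inversion at the carbinol carbon and delivers 29.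

Step 22 (kinetic protonation at C11; the selectivity rests on the convex-face preference). The fallback sets out from 31 and comes back at 37, replacing protonation by face-selective hydrogenation. The lithium enolate of 31 is treated with Eschenmoser's salt to give the Mannich base (3R)-3-[(dimethylamino)methyl] lactone F2. Quaternisation with MeI and elimination with NaHCO3 give the α-methylene lactone F3. Ozonolysis at −78 °C to a Sudan III end point cleaves only the electron-rich side-chain alkene and gives the keto α-methylene lactone F4. Hydrogenation with RhCl(PPh3)3/H2 adds hydrogen from the convex face and gives 37.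

Step 25 (angeloylation of a hindered secondary alcohol; slow acylation and Z to E isomerisation). The fallback sets out from 38 and comes back at 41, building the angelate on the substrate instead of transferring it. Esterification with but-2-ynoic acid (DIC, DMAP, 0 °C) gives the but-2-ynoate F5. Pd(PPh3)4-catalysed syn-hydrostannation with Bu3SnH gives the (2E)-2-(tributylstannyl)but-2-enoate F6. Stille methylation (MeI, Pd2(dba)3, AsPh3, CuI, DMF) with retention of geometry gives 41.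

**Further compounds**
F1 | step 18 | 2-[(1S,2S,4R,5S)-2,4-dihydroxy-5-methyl-3-oxo-4-[(4R)-4-(TBDPSO)pent-1-en-2-yl]cycloheptyl]acetic acid | O=C1[C@@H](O)[C@H](CC(=O)O)CC[C@H](C)[C@@]1(O)C(=C)C[C@@H](C)O[Si](c1ccccc1)(c1ccccc1)C(C)(C)C
F2 | step 22 | (3R,3aS,6S,7R,8S,8aR)-3-[(dimethylamino)methyl]-6-methyl-7-[(4R)-4-(TBDPSO)pent-1-en-2-yl]-7,8-bis(TESO)octahydro-2H-cyclohepta[b]furan-2-one | CC[Si](CC)(CC)O[C@H]1[C@@H]2OC(=O)[C@@H](CN(C)C)[C@@H]2CC[C@H](C)[C@@]1(O[Si](CC)(CC)CC)C(=C)C[C@@H](C)O[Si](c1ccccc1)(c1ccccc1)C(C)(C)C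
F3 | step 22 | (3aS,6S,7R,8S,8aR)-6-methyl-3-methylidene-7-[(4R)-4-(TBDPSO)pent-1-en-2-yl]-7,8-bis(TESO)octahydro-2H-cyclohepta[b]furan-2-one | CC[Si](CC)(CC)O[C@H]1[C@@H]2OC(=O)C(=C)[C@@H]2CC[C@H](C)[C@@]1(O[Si](CC)(CC)CC)C(=C)C[C@@H](C)O[Si](c1ccccc1)(c1ccccc1)C(C)(C)C
F4 | step 22 | (3aS,6S,7S,8S,8aR)-6-methyl-3-methylidene-7-[(3R)-3-(TBDPSO)butanoyl]-7,8-bis(TESO)octahydro-2H-cyclohepta[b]furan-2-one | CC[Si](CC)(CC)O[C@H]1[C@@H]2OC(=O)C(=C)[C@@H]2CC[C@H](C)[C@@]1(O[Si](CC)(CC)CC)C(=O)C[C@@H](C)O[Si](c1ccccc1)(c1ccccc1)C(C)(C)C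
F5 | step 25 | (3R,3aS,6S,7S,8S,8aR)-7-hydroxy-3,6-dimethyl-2-oxo-7-[(3R)-3-(TBDPSO)butanoyl]octahydro-2H-cyclohepta[b]furan-8-yl but-2-ynoate | CC#CC(=O)O[C@H]1[C@@H]2OC(=O)[C@H](C)[C@@H]2CC[C@H](C)[C@@]1(O)C(=O)C[C@@H](C)O[Si](c1ccccc1)(c1ccccc1)C(C)(C)C
F6 | step 25 | (3R,3aS,6S,7S,8S,8aR)-7-hydroxy-3,6-dimethyl-2-oxo-7-[(3R)-3-(TBDPSO)butanoyl]octahydro-2H-cyclohepta[b]furan-8-yl (2E)-2-(tributylstannyl)but-2-enoate | C/C=C(/[Sn](CCCC)(CCCC)CCCC)C(=O)O[C@H]1[C@@H]2OC(=O)[C@H](C)[C@@H]2CC[C@H](C)[C@@]1(O)C(=O)C[C@@H](C)O[Si](c1ccccc1)(c1ccccc1)C(C)(C)C
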